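## Retrosynthetic overview

1. Target ⇐ Mitsunobu inversion/acetylation at C13 ⇐ hydroxyl-directed epoxidation of the 11,12-alkene ⇐ 13-hydroxy cembranolide.
2. α-Methylene-γ-lactone ⇐ oxidative lactonisation of a 2,16-diol; the C1–C2 bond, both ring-fusion stereocentres and the 14-membered carbocycle ⇐ [2,3]-Wittig ring contraction of a 17-membered bis-allylic ether.
3. 17-Membered ether ⇐ B-alkyl Suzuki ring closure (C8–C9) ⇐ open-chain ether enoate ⇐ one-pot oxa-Michael/Horner–Wadsworth–Emmons union of an allylic alcohol (from geranyl acetate), ethyl 2-(diethoxyphosphoryl)acrylate and a dienal.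
4. Dienal (C9–C14 and C1, carrying the only bought stereocentre, C13) ⇐ (S)-α-hydroxy-γ-butyrolactone.
5. Ring order: 17-membered ether → 14-membered carbocycle → γ-lactone → epoxide.

Assumption: atom labels C1–C20 are the cembrane numbers of the target (C1 = ring-fusion CH bearing C15, C2 = lactone CH–O, C13 = CH–OAc; read from the SMILES as 1S,2S,11S,12R,13R, 3E,7Z), and (S)-α-hydroxy-γ-butyrolactone, geranyl acetate, ethyl 2-(diethoxyphosphoryl)acrylate and (1-iodoethyl)triphenylphosphonium iodide are taken as purchased.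

## Route

Step 1
Reactants: 1 (S)-3-hydroxyoxolan-2-one
Product: 2 (S)-3-[(tert-butyldimethylsilyl)oxy]oxolan-2-one
Conditions: TBSCl, imidazole, DMF, rt
Reagents that add atoms: tert-butyldimethylsilyl chloride CC(C)(C)[Si](C)(C)Cl
Why: Imidazole-promoted silyl ether formation masks the hydroxyl of the bought stereocentre (C13, S) without touching it.

Step 2
Reactants: 2 (S)-3-[(tert-butyldimethylsilyl)oxy]oxolan-2-one
Product: 3 (3S)-3-[(tert-butyldimethylsilyl)oxy]oxolan-2-ol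
Conditions: i-Bu2AlH (1.1 equiv), CH2Cl2, −78 °C
Reagents that add atoms: none
Why: Half-reduction of the lactone stops at the lactol because the tetrahedral aluminium alkoxide is stable at −78 °C.

Step 3
Reactants: 3 (3S)-3-[(tert-butyldimethylsilyl)oxy]oxolan-2-ol
Product: 4 (S)-3-[(tert-butyldimethylsilyl)oxy]pent-4-yn-1-ol
Conditions: dimethyl (1-diazo-2-oxopropyl)phosphonate, K2CO3, MeOH, 0 °C to rt
Reagents that add atoms: dimethyl (1-diazo-2-oxopropyl)phosphonate CC(=O)C(=[N+]=[N-])P(=O)(OC)OC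
Why: Ohira–Bestmann (Seyferth–Gilbert) homologation of the ring-opened α-silyloxy aldehyde gives the terminal alkyne (C11≡C12) under carbonate conditions mild enough to leave C13 unepimerised.

Step 4
Reactants: 4 (S)-3-[(tert-butyldimethylsilyl)oxy]pent-4-yn-1-ol
Product: 6 (3S,4E)-3-[(tert-butyldimethylsilyl)oxy]-4-methylhepta-4,6-dien-1-ol, via vinylalane 5 (not isolated)
Conditions: Me3Al (3.5 equiv), Cp2ZrCl2 (zirconocene dichloride, 0.25 equiv), CH2Cl2, 0 °C to rt; then vinyl bromide, Pd(PPh3)4 (5 mol %), ZnCl2, THF, rt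
Reagents that add atoms: trimethylaluminium C[Al](C)C; vinyl bromide C=CBr
Why: Negishi zirconium-catalysed syn-carboalumination puts the methyl on C12 and aluminium on C11 (E geometry), and palladium-catalysed cross-coupling of the alkenylalane with vinyl bromide proceeds with retention to the E-diene.

Step 5
Reactants: 6 (3S,4E)-3-[(tert-butyldimethylsilyl)oxy]-4-methylhepta-4,6-dien-1-ol
Product: 7 (3S,4E)-3-[(tert-butyldimethylsilyl)oxy]-4-methylhepta-4,6-dienal
Conditions: Dess–Martin periodinane, NaHCO3, CH2Cl2, 0 °C (used at once)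
Reagents that add atoms: none
Why: Buffered Dess–Martin oxidation gives the β-silyloxy aldehyde without β-elimination.

Step 6
Reactants: 8 geranyl acetate [(2E)-3,7-dimethylocta-2,6-dien-1-yl acetate]
Product: 9 (2E)-3-methyl-6-oxohex-2-en-1-yl acetate
Conditions: O3 (1 equiv), CH2Cl2/pyridine, −78 °C; then Me2S
Reagents that add atoms: ozone [O-][O+]=O
Why: Chemoselective ozonolysis cleaves the electron-rich remote trisubstituted alkene, since the alkene next to the allylic acetate is inductively deactivated.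

Step 7
Reactants: 9 (2E)-3-methyl-6-oxohex-2-en-1-yl acetate
Product: 10 (2E,6Z)-7-iodo-3-methylocta-2,6-dien-1-yl acetate
Conditions: (1-iodoethyl)triphenylphosphonium iodide, NaN(SiMe3)2, THF, −78 °C; then 9, DMPU, −78 to −20 °C
Reagents that add atoms: (1-iodoethyl)triphenylphosphonium iodide CC(I)[P+](c1ccccc1)(c1ccccc1)c1ccccc1.[I-]
Why: Stork–Zhao Wittig olefination with the α-iodo ylide gives the Z-configured α-methyl vinyl iodide (iodine cis to the chain), which fixes the later 7Z alkene.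

Step 8
Reactants: 10 (2E,6Z)-7-iodo-3-methylocta-2,6-dien-1-yl acetate
Product: 11 (2E,6Z)-7-iodo-3-methylocta-2,6-dien-1-ol
Conditions: K2CO3 (cat.), MeOH, 0 °C
Reagents that add atoms: none
Why: Base-catalysed transesterification (methanolysis) frees the allylic alcohol without affecting the vinyl iodide.

Step 9
Reactants: 11 (2E,6Z)-7-iodo-3-methylocta-2,6-dien-1-ol; 12 ethyl 2-(diethoxyphosphoryl)prop-2-enoate; 7 (3S,4E)-3-[(tert-butyldimethylsilyl)oxy]-4-methylhepta-4,6-dienal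
Product: 14 ethyl (2E,5S,6E)-5-[(tert-butyldimethylsilyl)oxy]-2-({[(2E,6Z)-7-iodo-3-methylocta-2,6-dien-1-yl]oxy}methyl)-6-methylnona-2,6,8-trienoate, via phosphonate carbanion 13 (not isolated)
Conditions: NaH (1.0 equiv), THF, 0 °C; 12; then 7, −78 to 0 °C
Reagents that add atoms: none
Why: Tandem oxa-Michael addition/Horner–Wadsworth–Emmons olefination gives the E-enoate (ester trans to C14), so the ether CH2 (C17) is cis to C14 as the later syn-selective rearrangement needs.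

Step 10
Reactants: 14 ethyl (2E,5S,6E)-5-[(tert-butyldimethylsilyl)oxy]-2-({[(2E,6Z)-7-iodo-3-methylocta-2,6-dien-1-yl]oxy}methyl)-6-methylnona-2,6,8-trienoate
Product: 16 ethyl (3E,7Z,11E,13S,15E)-13-[(tert-butyldimethylsilyl)oxy]-4,8,12-trimethyl-1-oxacycloheptadeca-3,7,11,15-tetraene-16-carboxylate, via B-alkyl-9-BBN 15 (not isolated)
Conditions: 9-BBN, THF, rt; then slow addition to [1,1′-bis(diphenylphosphino)ferrocene]palladium dichloride Pd(dppf)Cl2 (20 mol %), AsPh3, Cs2CO3, DMF/THF/H2O, 45 °C, 1 mM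
Reagents that add atoms: none
Why: 9-BBN hydroborates only the terminal vinyl group (anti-Markovnikov), and intramolecular B-alkyl Suzuki–Miyaura coupling with the vinyl iodide at high dilution closes the 17-membered ring with retention of the Z geometry at C7=C8.

Step 11
Reactants: 16 ethyl (3E,7Z,11E,13S,15E)-13-[(tert-butyldimethylsilyl)oxy]-4,8,12-trimethyl-1-oxacycloheptadeca-3,7,11,15-tetraene-16-carboxylate
Product: 17 [(3E,7Z,11E,13S,15Z)-13-[(tert-butyldimethylsilyl)oxy]-4,8,12-trimethyl-1-oxacycloheptadeca-3,7,11,15-tetraen-16-yl]methanol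
Conditions: i-Bu2AlH (2.5 equiv), CH2Cl2, −78 °C
Reagents that add atoms: none
Why: 1,2-Reduction of the enoate to the allylic alcohol removes the Michael acceptor before the carbanion step.

Step 12
Reactants: 17 [(3E,7Z,11E,13S,15Z)-13-[(tert-butyldimethylsilyl)oxy]-4,8,12-trimethyl-1-oxacycloheptadeca-3,7,11,15-tetraen-16-yl]methanol
Product: 19 2-[(1S,2S,3E,7Z,11E,13S)-13-[(tert-butyldimethylsilyl)oxy]-2-hydroxy-4,8,12-trimethylcyclotetradeca-3,7,11-trien-1-yl]prop-2-en-1-ol, via dilithio species 18 (not isolated)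
Conditions: n-BuLi (2.5 equiv), THF, −78 to −20 °C; aq NH4Cl
Reagents that add atoms: none
Why: Lithiation of the ether CH2 next to the geranyl-type alkene (C2) triggers a [2,3]-Wittig sigmatropic shift onto C1 that forms the C1–C2 bond and contracts the ring from 17 to 14 atoms; the cis relation of C17 and C14 gives the syn (1,2-cis) product through the envelope transition state with the vinyl group exo, and the C13 silyloxy centre, held anti to the forming bond by allylic strain with its bulky OSi group turned away from C1, is expected (a model-based prediction, not a secured outcome) to direct C2 to the face that gives 1S,2S.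

Step 13
Reactants: 19 2-[(1S,2S,3E,7Z,11E,13S)-13-[(tert-butyldimethylsilyl)oxy]-2-hydroxy-4,8,12-trimethylcyclotetradeca-3,7,11-trien-1-yl]prop-2-en-1-ol
Product: 22 (1S,2S,3E,7Z,11E,13S)-13-[(tert-butyldimethylsilyl)oxy]cembra-3,7,11,15(17)-tetraen-16,2-olide, via hydroxy enal 20 (not isolated), via lactol 21 (not isolated)
Conditions: TEMPO (20 mol %), PhI(OAc)2 (2.5 equiv), CH2Cl2, rt
Reagents that add atoms: none
Why: Oxidative lactonisation, in which TEMPO/PhI(OAc)2 oxidises only the primary allylic alcohol, the C2 hydroxyl traps the aldehyde as a lactol, and the lactol is oxidised on to the cis-fused α-methylene-γ-butyrolactone with no stereocentre touched.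

Step 14
Reactants: 22 (1S,2S,3E,7Z,11E,13S)-13-[(tert-butyldimethylsilyl)oxy]cembra-3,7,11,15(17)-tetraen-16,2-olide
Product: 23 (1S,2S,3E,7Z,11E,13S)-13-hydroxycembra-3,7,11,15(17)-tetraen-16,2-olide
Conditions: HF·pyridine, THF/pyridine, 0 °C to rt
Reagents that add atoms: none
Why: Fluoride-mediated desilylation under weakly acidic conditions frees the C13 allylic alcohol without conjugate addition to the methylene lactone.

Step 15
Reactants: 23 (1S,2S,3E,7Z,11E,13S)-13-hydroxycembra-3,7,11,15(17)-tetraen-16,2-olide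
Product: 24 (1S,2S,3E,7Z,11S,12S,13S)-11,12-epoxy-13-hydroxycembra-3,7,15(17)-trien-16,2-olide
Conditions: VO(acac)2 (5 mol %), t-BuOOH, CH2Cl2, 0 °C to rt
Reagents that add atoms: tert-butyl hydroperoxide CC(C)(C)OO
Why: Hydroxyl-directed vanadium-catalysed epoxidation touches only the allylic-alcohol alkene and, with H13 eclipsing the C12 methyl to avoid A(1,2) strain, delivers oxygen syn to the hydroxyl to give the erythro epoxy alcohol, setting C11 and C12 from C13.

Step 16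
Reactants: 24 (1S,2S,3E,7Z,11S,12S,13S)-11,12-epoxy-13-hydroxycembra-3,7,15(17)-trien-16,2-olide
Product: 25 (1S,2S,3E,7Z,11S,12R,13R)-13-acetoxy-11,12-epoxycembra-3,7,15(17)-trien-16,2-olide
Conditions: PPh3, DIAD, AcOH, toluene, 0 °C to rt
Reagents that add atoms: acetic acid CC(=O)O
Why: Mitsunobu esterification displaces the alkoxyphosphonium by acetate in an SN2 step with inversion, turning 13S into the 13R acetate of the target.

## Compound list

1 | (S)-3-hydroxyoxolan-2-one [(S)-α-hydroxy-γ-butyrolactone] | O[C@H]1CCOC1=O | starting material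
2 | (S)-3-[(tert-butyldimethylsilyl)oxy]oxolan-2-one | CC(C)(C)[Si](C)(C)O[C@H]1CCOC1=O | intermediate
3 | (3S)-3-[(tert-butyldimethylsilyl)oxy]oxolan-2-ol (lactol, both anomers) | CC(C)(C)[Si](C)(C)O[C@H]1CCOC1O | intermediate
4 | (S)-3-[(tert-butyldimethylsilyl)oxy]pent-4-yn-1-ol | C#C[C@H](CCO)O[Si](C)(C)C(C)(C)C | intermediate
5 | vinylalane: dimethyl[(1E,3S)-3-[(tert-butyldimethylsilyl)oxy]-5-[(dimethylalumanyl)oxy]-2-methylpent-1-en-1-yl]alumane | C[Al](C)/C=C(\C)[C@H](CCO[Al](C)C)O[Si](C)(C)C(C)(C)C | intermediate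
6 | (3S,4E)-3-[(tert-butyldimethylsilyl)oxy]-4-methylhepta-4,6-dien-1-ol | C=C/C=C(\C)[C@H](CCO)O[Si](C)(C)C(C)(C)C | intermediate
7 | (3S,4E)-3-[(tert-butyldimethylsilyl)oxy]-4-methylhepta-4,6-dienal | C=C/C=C(\C)[C@H](CC=O)O[Si](C)(C)C(C)(C)C | intermediate
8 | geranyl acetate [(2E)-3,7-dimethylocta-2,6-dien-1-yl acetate] | CC(C)=CCC/C(C)=C/COC(C)=O | starting material
9 | (2E)-3-methyl-6-oxohex-2-en-1-yl acetate | O=CCC/C(C)=C/COC(C)=O | intermediate
10 | (2E,6Z)-7-iodo-3-methylocta-2,6-dien-1-yl acetate | C/C(I)=C/CC/C(C)=C/COC(C)=O | intermediate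
11 | (2E,6Z)-7-iodo-3-methylocta-2,6-dien-1-ol | C/C(I)=C/CC/C(C)=C/CO | intermediate
12 | ethyl 2-(diethoxyphosphoryl)prop-2-enoate | C=C(C(=O)OCC)P(=O)(OCC)OCC | starting material
13 | phosphonate carbanion: sodium salt of ethyl 2-(diethoxyphosphoryl)-3-{[(2E,6Z)-7-iodo-3-methylocta-2,6-dien-1-yl]oxy}propanoate | CCOC(=O)[C-](COC/C=C(C)/CC/C=C(/C)I)P(=O)(OCC)OCC.[Na+] | intermediate
14 | ethyl (2E,5S,6E)-5-[(tert-butyldimethylsilyl)oxy]-2-({[(2E,6Z)-7-iodo-3-methylocta-2,6-dien-1-yl]oxy}methyl)-6-methylnona-2,6,8-trienoate | CCOC(=O)/C(COC/C=C(C)/CC/C=C(/C)I)=C/C[C@H](O[Si](C)(C)C(C)(C)C)/C(C)=C/C=C | intermediate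
15 | B-alkyl-9-BBN: ethyl (2E,5S,6E)-9-(9-borabicyclo[3.3.1]nonan-9-yl)-5-[(tert-butyldimethylsilyl)oxy]-2-({[(2E,6Z)-7-iodo-3-methylocta-2,6-dien-1-yl]oxy}methyl)-6-methylnona-2,6-dienoate | CCOC(=O)/C(COC/C=C(C)/CC/C=C(/C)I)=C/C[C@H](O[Si](C)(C)C(C)(C)C)/C(C)=C/CCB1C2CCCC1CCC2 | intermediate
16 | ethyl (3E,7Z,11E,13S,15E)-13-[(tert-butyldimethylsilyl)oxy]-4,8,12-trimethyl-1-oxacycloheptadeca-3,7,11,15-tetraene-16-carboxylate | CCOC(=O)/C1=C/C[C@H](O[Si](C)(C)C(C)(C)C)/C(C)=C/CC/C(C)=C\CC/C(C)=C/COC1 | intermediate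
17 | [(3E,7Z,11E,13S,15Z)-13-[(tert-butyldimethylsilyl)oxy]-4,8,12-trimethyl-1-oxacycloheptadeca-3,7,11,15-tetraen-16-yl]methanol | OC/C1=C/C[C@H](O[Si](C)(C)C(C)(C)C)/C(C)=C/CC/C(C)=C\CC/C(C)=C/COC1 | intermediate
18 | dilithio species: lithium alkoxide of 17 lithiated at ring carbon 2 (the ether CH2 next to the 3,4-alkene) | [Li]OC/C1=C/C[C@H](O[Si](C)(C)C(C)(C)C)/C(C)=C/CC/C(C)=C\CC/C(C)=C/C([Li])OC1 | intermediate
19 | 2-[(1S,2S,3E,7Z,11E,13S)-13-[(tert-butyldimethylsilyl)oxy]-2-hydroxy-4,8,12-trimethylcyclotetradeca-3,7,11-trien-1-yl]prop-2-en-1-ol | C=C(CO)[C@@H]1C[C@H](O[Si](C)(C)C(C)(C)C)/C(C)=C/CC/C(C)=C\CC/C(C)=C/[C@@H]1O | intermediate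
20 | hydroxy enal: 2-[(1S,2S,3E,7Z,11E,13S)-13-[(tert-butyldimethylsilyl)oxy]-2-hydroxy-4,8,12-trimethylcyclotetradeca-3,7,11-trien-1-yl]prop-2-enal | C=C(C=O)[C@@H]1C[C@H](O[Si](C)(C)C(C)(C)C)/C(C)=C/CC/C(C)=C\CC/C(C)=C/[C@@H]1O | intermediate
21 | lactol: (1S,2S,3E,7Z,11E,13S)-13-[(tert-butyldimethylsilyl)oxy]-2,16-epoxycembra-3,7,11,15(17)-tetraen-16-ol (both anomers) | C=C1C(O)O[C@H]2/C=C(\C)CC/C=C(/C)CC/C=C(\C)[C@@H](O[Si](C)(C)C(C)(C)C)C[C@@H]12 | intermediate
22 | (1S,2S,3E,7Z,11E,13S)-13-[(tert-butyldimethylsilyl)oxy]cembra-3,7,11,15(17)-tetraen-16,2-olide | C=C1C(=O)O[C@H]2/C=C(\C)CC/C=C(/C)CC/C=C(\C)[C@@H](O[Si](C)(C)C(C)(C)C)C[C@@H]12 | intermediate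
23 | (1S,2S,3E,7Z,11E,13S)-13-hydroxycembra-3,7,11,15(17)-tetraen-16,2-olide | C=C1C(=O)O[C@H]2/C=C(\C)CC/C=C(/C)CC/C=C(\C)[C@@H](O)C[C@@H]12 | intermediate
24 | (1S,2S,3E,7Z,11S,12S,13S)-11,12-epoxy-13-hydroxycembra-3,7,15(17)-trien-16,2-olide (C12 has the same spatial arrangement as in 25; only its label changes with the C13 substituent) | C=C1C(=O)O[C@H]2/C=C(\C)CC/C=C(/C)CC[C@@H]3O[C@@]3(C)[C@@H](O)C[C@@H]12 | intermediate
25 | (1S,2S,3E,7Z,11S,12R,13R)-13-acetoxy-11,12-epoxycembra-3,7,15(17)-trien-16,2-olide (CNP0146076.3) | C=C1C(=O)O[C@H]2/C=C(\C)CC/C=C(/C)CC[C@@H]3O[C@@]3(C)[C@H](OC(C)=O)C[C@@H]12 | target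

## Step count and risks

Total step count: 16. Longest linear sequence: 13 steps (1 to 25 through steps 1–5 and 9–16; the geranyl acetate branch is steps 6–8).

Steps most likely to fail:

Step 12 (ring contraction). The C16 lithium alkoxide may steer metalation to the neighbouring ether CH2 (C17) or favour a [1,2]-shift, and the remote induction from C13 is the least secure stereochemical element of the route. The facial sense is a model-based prediction; if it is reversed, the fallback below does not correct it. The fallback addresses the metalation risk only. It sets out from 17 and comes back at 19. Silylation of 17 (Et3SiCl, imidazole) gives the triethylsilyl ether [(3E,7Z,11E,13S,15E)-13-[(tert-butyldimethylsilyl)oxy]-4,8,12-trimethyl-1-oxacycloheptadeca-3,7,11,15-tetraen-16-yl]methyl triethylsilyl ether F5, which carries no alkoxide. Its mono-anionic ring contraction (n-BuLi, THF, −78 °C) gives (1S,2E,6Z,10E,12S,14S)-12-[(tert-butyldimethylsilyl)oxy]-3,7,11-trimethyl-14-{3-[(triethylsilyl)oxy]prop-1-en-2-yl}cyclotetradeca-2,6,10-trien-1-ol F6. PPTS in MeOH then cleaves only the primary triethylsilyl ether and returns 19.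

Step 10 (hydroboration and macrocyclic B-alkyl Suzuki coupling). Hydroboration of the diene terminus and the high-dilution cross-coupling may give oligomers or protodeboronation. The fallback closes the ring by olefination instead; it sets out from 6, 11 and 12 and comes back at 16. Alcohol 11 is added to 12 with catalytic KOt-Bu to give the neutral phosphonate ethyl 2-(diethoxyphosphoryl)-3-{[(2E,6Z)-7-iodo-3-methylocta-2,6-dien-1-yl]oxy}propanoate F1. Diene alcohol 6 is hydroborated to 9-[(3E,5S)-5-[(tert-butyldimethylsilyl)oxy]-7-hydroxy-4-methylhept-3-en-1-yl]-9-borabicyclo[3.3.1]nonane F2 and coupled intermolecularly with F1 (Pd(dppf)Cl2, AsPh3, Cs2CO3). This gives ethyl 2-(diethoxyphosphoryl)-3-{[(2E,6Z,10E,12S)-12-[(tert-butyldimethylsilyl)oxy]-14-hydroxy-3,7,11-trimethyltetradeca-2,6,10-trien-1-yl]oxy}propanoate F3. Dess–Martin oxidation gives ethyl 2-(diethoxyphosphoryl)-3-{[(2E,6Z,10E,12S)-12-[(tert-butyldimethylsilyl)oxy]-3,7,11-trimethyl-14-oxotetradeca-2,6,10-trien-1-yl]oxy}propanoate F4. Intramolecular Horner–Wadsworth–Emmons reaction (LiCl, DBU, MeCN, high dilution) then closes the 17-membered ring to 16.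

Step 16 (Mitsunobu inversion). The carbinol lies between a fully substituted epoxide carbon and a ring CH2, so displacement may be slow or give elimination. The fallback separates activation from displacement; it sets out from 24 and comes back at 25. Chloromethanesulfonyl chloride and pyridine give (1S,2S,3E,7Z,11S,12R,13S)-11,12-epoxy-16-oxo-2,16-epoxycembra-3,7,15(17)-trien-13-yl chloromethanesulfonate F7, and CsOAc with 18-crown-6 in toluene at 80 °C displaces the sulfonate with inversion to give 25.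

Further compounds
F1 | step 10 | ethyl 2-(diethoxyphosphoryl)-3-{[(2E,6Z)-7-iodo-3-methylocta-2,6-dien-1-yl]oxy}propanoate | CCOC(=O)C(COC/C=C(C)/CC/C=C(/C)I)P(=O)(OCC)OCC
F2 | step 10 | 9-[(3E,5S)-5-[(tert-butyldimethylsilyl)oxy]-7-hydroxy-4-methylhept-3-en-1-yl]-9-borabicyclo[3.3.1]nonane | OCC[C@H](O[Si](C)(C)C(C)(C)C)/C(C)=C/CCB1C2CCCC1CCC2
F3 | step 10 | ethyl 2-(diethoxyphosphoryl)-3-{[(2E,6Z,10E,12S)-12-[(tert-butyldimethylsilyl)oxy]-14-hydroxy-3,7,11-trimethyltetradeca-2,6,10-trien-1-yl]oxy}propanoate | CCOC(=O)C(COC/C=C(C)/CC/C=C(/C)CC/C=C(\C)[C@H](CCO)O[Si](C)(C)C(C)(C)C)P(=O)(OCC)OCC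
F4 | step 10 | ethyl 2-(diethoxyphosphoryl)-3-{[(2E,6Z,10E,12S)-12-[(tert-butyldimethylsilyl)oxy]-3,7,11-trimethyl-14-oxotetradeca-2,6,10-trien-1-yl]oxy}propanoate | CCOC(=O)C(COC/C=C(C)/CC/C=C(/C)CC/C=C(\C)[C@H](CC=O)O[Si](C)(C)C(C)(C)C)P(=O)(OCC)OCC
F5 | step 12 | [(3E,7Z,11E,13S,15E)-13-[(tert-butyldimethylsilyl)oxy]-4,8,12-trimethyl-1-oxacycloheptadeca-3,7,11,15-tetraen-16-yl]methyl triethylsilyl ether | CC[Si](CC)(CC)OC/C1=C/C[C@H](O[Si](C)(C)C(C)(C)C)/C(C)=C/CC/C(C)=C\CC/C(C)=C/COC1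
F6 | step 12 | (1S,2E,6Z,10E,12S,14S)-12-[(tert-butyldimethylsilyl)oxy]-3,7,11-trimethyl-14-{3-[(triethylsilyl)oxy]prop-1-en-2-yl}cyclotetradeca-2,6,10-trien-1-ol | C=C(CO[Si](CC)(CC)CC)[C@@H]1C[C@H](O[Si](C)(C)C(C)(C)C)/C(C)=C/CC/C(C)=C\CC/C(C)=C/[C@@H]1O
F7 | step 16 | (1S,2S,3E,7Z,11S,12R,13S)-11,12-epoxy-16-oxo-2,16-epoxycembra-3,7,15(17)-trien-13-yl chloromethanesulfonate | C=C1C(=O)O[C@H]2/C=C(\C)CC/C=C(/C)CC[C@@H]3O[C@@]3(C)[C@@H](OS(=O)(=O)CCl)C[C@@H]12
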